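**Plan**
- The target is read as (13S)-3β,7α-diacetoxylabd-8(17)-en-15-oic acid. Working backwards, the acetates come off, the C7 oxygen is traced to an allylic oxidation and C17 to a Wittig reaction, which leaves a 17-nor-8-ketone.
- Ring B then holds an sp2 carbon (C8) between C7 and C9, so C7=C8(OMe)–C9=C10 can be a 2-methoxy-1,3-diene. C5=C6 with a removable sulfonyl group on C6 is the dienophile, and C1–C4 of ring A is the four-atom tether between C10 and C5. A retro intramolecular Diels–Alder reaction therefore cuts C5–C10 and C6–C7 and opens both rings to an acyclic 1,7,9-decatriene.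
- Forward, the triene is built from (R)-pantolactone (C2–C5, C18, C19), methyl acetoacetate (C8–C10, C20) and monomethyl (R)-3-methylglutarate (C11–C16) by C9–C11 alkylation and a geometry-retaining C1–C10 Suzuki coupling on an (E)-enol tosylate. Rings B and A then close together in step 14.
- Stereochemistry: C3 and C13 are bought. C5 and C10 are relayed from C3 in the cycloaddition. C9 settles under thermodynamic control when the enol ether is hydrolysed. C7 comes from an axial-selective allylic oxidation.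

Key step: step 14

Remark: atoms are numbered as in labdane (decalin C1–C10, side chain C11–C15, C16 on C13, C17 on C8, C18 and C19 on C4, C20 on C10), monomethyl (R)-3-methylglutarate is taken to be purchasable in enantiopure form, and the SMILES of the Tebbe reagent shows its covalent skeleton Cp2Ti(Cl)–CH2–AlMe2, the chloride bridge to aluminium being a dative contact.

**Route**

Step 1
Reactants: 1 (R)-pantolactone
Product: 2 (3R)-3-(methoxymethoxy)-4,4-dimethyloxolan-2-one
Conditions: MOMCl, i-Pr2NEt, CH2Cl2, 0 °C to rt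
Reagents that add atoms: chloromethyl methyl ether, COCCl
Why: Alkoxymethylation of the secondary hydroxyl (Williamson-type etherification under a hindered amine base) is routine, and the mild base leaves the α-stereocenter, the future C3, untouched.

Step 2
Reactants: 2 (3R)-3-(methoxymethoxy)-4,4-dimethyloxolan-2-one
Product: 3 (3R)-3-(methoxymethoxy)-4,4-dimethyloxolan-2-ol (lactol; anomer mixture)
Conditions: i-Bu2AlH (1.1 equiv), CH2Cl2, −78 °C; aq. KNaC4H4O6
Reagents that add atoms: none
Why: Partial reduction of a lactone with i-Bu2AlH stops at the lactol because the tetrahedral aluminium hemiacetal is stable at −78 °C.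

Step 3
Reactants: 3 (3R)-3-(methoxymethoxy)-4,4-dimethyloxolan-2-ol
Product: 4 (3S)-3-(methoxymethoxy)-2,2-dimethylpent-4-en-1-ol
Conditions: Ph3PCH3Br, KN(SiMe3)2 (3 equiv), THF, 0 °C to 40 °C
Reagents that add atoms: methyltriphenylphosphonium bromide, C[P+](c1ccccc1)(c1ccccc1)c1ccccc1.[Br-]
Why: Wittig methylenation of the ring-opened hydroxy aldehyde adds C1 as a terminal vinyl group, and olefination by the non-stabilised ylide should outrun epimerisation of the α-alkoxy center.

Step 4
Reactants: 5 monomethyl (R)-3-methylglutarate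
Product: 6 methyl (3R)-5-hydroxy-3-methylpentanoate
Conditions: BH3·SMe2, THF, 0 °C to rt; MeOH quench
Reagents that add atoms: none
Why: Borane reduces a carboxylic acid far faster than an ester (chemoselective acyloxyborane reduction), so only the acid terminus, the future C15, becomes a primary alcohol and the C13 stereocenter is not involved.

Step 5
Reactants: 6 methyl (3R)-5-hydroxy-3-methylpentanoate
Product: 7 methyl (3R)-5-[(tert-butyldimethylsilyl)oxy]-3-methylpentanoate
Conditions: TBSCl, imidazole, DMF, rt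
Reagents that add atoms: tert-butyldimethylsilyl chloride, CC(C)(C)[Si](C)(C)Cl
Why: Imidazole-promoted silylation of a primary alcohol is routine and prevents lactonisation of the hydroxy ester.

Step 6
Reactants: 7 methyl (3R)-5-[(tert-butyldimethylsilyl)oxy]-3-methylpentanoate
Product: 8 (3S)-5-[(tert-butyldimethylsilyl)oxy]-3-methylpentan-1-ol
Conditions: LiAlH4, Et2O, 0 °C
Reagents that add atoms: none
Why: Hydride reduction of the ester gives the primary alcohol at the future C11 while the silyl ether survives at 0 °C.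

Step 7
Reactants: 8 (3S)-5-[(tert-butyldimethylsilyl)oxy]-3-methylpentan-1-ol
Product: 9 tert-butyl{[(3R)-5-iodo-3-methylpentyl]oxy}dimethylsilane
Conditions: I2, PPh3, imidazole, CH2Cl2, 0 °C
Reagents that add atoms: iodine, II
Why: Appel-type iodination proceeds by SN2 displacement of the alkoxyphosphonium ion at the primary carbon, far from the stereocenter.

Step 8
Reactants: 10 methyl acetoacetate; 9 tert-butyl{[(3R)-5-iodo-3-methylpentyl]oxy}dimethylsilane
Product: 11 methyl (5S)-2-acetyl-7-[(tert-butyldimethylsilyl)oxy]-5-methylheptanoate (C2 epimer mixture)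
Conditions: K2CO3, acetone, 56 °C
Reagents that add atoms: none
Why: The acetoacetic ester alkylation joins C9 to C11 through C-alkylation of the soft enolate by a primary iodide, and the new C9 center is of no consequence because it becomes sp2 in the next step.

Step 9
Reactants: 11 methyl (5S)-2-acetyl-7-[(tert-butyldimethylsilyl)oxy]-5-methylheptanoate
Product: 12 methyl (2E)-2-{(3S)-5-[(tert-butyldimethylsilyl)oxy]-3-methylpentyl}-3-[(4-methylbenzenesulfonyl)oxy]but-2-enoate
Conditions: TsCl, N-methylimidazole, Et3N, MeCN, 0 °C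
Reagents that add atoms: 4-methylbenzenesulfonyl chloride, Cc1ccc(cc1)S(=O)(=O)Cl
Why: O-Sulfonylation of the amine-generated, non-chelated enolate by the N-sulfonylimidazolium formed from TsCl and N-methylimidazole is the E-selective branch of the known stereocomplementary enol tosylation of α-substituted β-keto esters, so the tosyloxy group should end up trans to the ester and the C20 methyl cis to it.

Step 10
Reactants: 4 (3S)-3-(methoxymethoxy)-2,2-dimethylpent-4-en-1-ol; 12 methyl (2E)-2-{(3S)-5-[(tert-butyldimethylsilyl)oxy]-3-methylpentyl}-3-[(4-methylbenzenesulfonyl)oxy]but-2-enoate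
Product: 14 methyl (2E,6S)-2-{(3S)-5-[(tert-butyldimethylsilyl)oxy]-3-methylpentyl}-8-hydroxy-6-(methoxymethoxy)-3,7,7-trimethyloct-2-enoate, via bis-borane adduct 13 (not isolated)
Conditions: 4, 9-BBN-H (2.2 equiv), THF, 0 °C to rt; then 12, Pd(OAc)2 (cat.), SPhos, aq. K3PO4, THF, 60 °C
Reagents that add atoms: none
Why: 9-BBN adds to the terminal vinyl group in the anti-Markovnikov sense while the hydroxyl is held as a borinate, and the B-alkyl Suzuki–Miyaura coupling then replaces the activated β-tosyloxy group with retention of alkene geometry, forming C1–C10 with C1 trans to the ester.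

Step 11
Reactants: 14 methyl (2E,6S)-2-{(3S)-5-[(tert-butyldimethylsilyl)oxy]-3-methylpentyl}-8-hydroxy-6-(methoxymethoxy)-3,7,7-trimethyloct-2-enoate
Product: 15 (3S,6E)-7-{(3S)-5-[(tert-butyldimethylsilyl)oxy]-3-methylpentyl}-8-methoxy-3-(methoxymethoxy)-2,2,6-trimethylnona-6,8-dien-1-ol
Conditions: Cp2Ti(μ-CH2)(μ-Cl)AlMe2 (3 equiv), pyridine, THF–PhMe, −40 °C to 0 °C; aq. NaOH
Reagents that add atoms: Tebbe reagent Cp2Ti(μ-CH2)(μ-Cl)AlMe2, C[Al](C)C[Ti](Cl)(C1C=CC=C1)C1C=CC=C1
Why: Tebbe methylenation turns the ester carbonyl into a methyl enol ether, which adds C7 and unveils the 2-methoxy-1,3-diene without touching the C9=C10 geometry, the excess reagent covering the free hydroxyl.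

Step 12
Reactants: 15 (3S,6E)-7-{(3S)-5-[(tert-butyldimethylsilyl)oxy]-3-methylpentyl}-8-methoxy-3-(methoxymethoxy)-2,2,6-trimethylnona-6,8-dien-1-ol
Product: 16 (3S,6E)-7-{(3S)-5-[(tert-butyldimethylsilyl)oxy]-3-methylpentyl}-8-methoxy-3-(methoxymethoxy)-2,2,6-trimethylnona-6,8-dienal
Conditions: (n-Pr4N)RuO4 (cat.), N-methylmorpholine N-oxide, 4 Å MS, CH2Cl2, rt
Reagents that add atoms: none
Why: The Ley–Griffith oxidation is neutral and non-acidic, so the neopentyl alcohol should go to the non-enolisable aldehyde while the acid-labile enol ether diene is spared.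

Step 13
Reactants: 16 (3S,6E)-7-{(3S)-5-[(tert-butyldimethylsilyl)oxy]-3-methylpentyl}-8-methoxy-3-(methoxymethoxy)-2,2,6-trimethylnona-6,8-dienal
Product: 17 {[(1E,4S,7E)-8-{(3S)-5-[(tert-butyldimethylsilyl)oxy]-3-methylpentyl}-9-methoxy-4-(methoxymethoxy)-3,3,7-trimethyldeca-1,7,9-trien-1-yl]sulfonyl}benzene
Conditions: (EtO)2P(O)CH2SO2Ph, NaH, THF, 0 °C to rt
Reagents that add atoms: diethyl [(phenylsulfonyl)methyl]phosphonate, CCOP(=O)(CS(=O)(=O)c1ccccc1)OCC
Why: The Horner–Wadsworth–Emmons reaction of a sulfonyl-stabilised phosphonate with a hindered, non-enolisable aldehyde adds C6 and should give the (E)-vinyl sulfone, which is the activated dienophile.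

Step 14
Reactants: 17 {[(1E,4S,7E)-8-{(3S)-5-[(tert-butyldimethylsilyl)oxy]-3-methylpentyl}-9-methoxy-4-(methoxymethoxy)-3,3,7-trimethyldeca-1,7,9-trien-1-yl]sulfonyl}benzene
Product: 18 (13S)-15-[(tert-butyldimethylsilyl)oxy]-8-methoxy-3β-(methoxymethoxy)-6α-(phenylsulfonyl)-17-norlabd-8-ene
Conditions: PhMe (0.01 M), BHT, 160 °C, sealed tube
Reagents that add atoms: none
Why: Heating should trigger a concerted, asynchronous, suprafacial [4+2] cycloaddition between the 2-methoxy-1,3-diene C7=C8–C9=C10 and the sulfonyl-activated alkene C5=C6, the closest precedent being the thermal intramolecular Diels–Alder reaction of (E)-1-sulfonyl-1,7,9-decatrienes and of 2-alkoxy- or 2-silyloxydienes to trans-decalins. Ring B closes as the new cyclohexene (bonds C6–C7 and C5–C10, enol ether C8=C9 kept) and ring A closes in the same event as the six-membered ring spanned by the C1–C4 tether, a fused type 1 closure, because the bridged orientation that the polarisation of the 2-methoxydiene would prefer is out of geometric reach. C5 and the quaternary C10 are set together: with the tether on the outside (E) position of C10, the transition state that keeps the quaternary C4 exo and the sulfonyl group endo puts C5–H anti to the C10 methyl, which gives the trans ring fusion and a transient 6α-sulfone. The diene face is chosen by the C3 stereocenter, whose methoxymethoxy group should sit equatorial on the chair-like tether, so the bought C3 configuration is relayed to the 5α-H and 10β-methyl arrangement. The step needs trans over cis fusion and diastereofacial selectivity, and the E geometry of C9=C10 from steps 9 and 10, the gem-dimethyl group on C4 and the C3 substituent are the elements expected to secure them.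

Step 15
Reactants: 18 (13S)-15-[(tert-butyldimethylsilyl)oxy]-8-methoxy-3β-(methoxymethoxy)-6α-(phenylsulfonyl)-17-norlabd-8-ene
Product: 19 (13S)-15-[(tert-butyldimethylsilyl)oxy]-8-methoxy-3β-(methoxymethoxy)-17-norlabd-8-ene
Conditions: Na(Hg) (6%), Na2HPO4, MeOH–THF, −20 °C to 0 °C
Reagents that add atoms: none
Why: Reductive desulfonylation by single-electron transfer cleaves the C6–S bond and returns C6 as a methylene group, the phosphate buffer keeping the medium mild enough for the enol ether.

Step 16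
Reactants: 19 (13S)-15-[(tert-butyldimethylsilyl)oxy]-8-methoxy-3β-(methoxymethoxy)-17-norlabd-8-ene
Product: 20 (13S)-3β,15-dihydroxy-17-norlabdan-8-one
Conditions: 3 M HCl, MeOH–H2O, 50 °C
Reagents that add atoms: water, O
Why: Aqueous acid hydrolyses the enol ether to the C8 ketone and cleaves the methoxymethyl and silyl ethers in the same operation, and because C9 is protonated reversibly next to the ketone it should settle as the equatorial side chain (9α-H) whichever face is protonated first.

Step 17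
Reactants: 20 (13S)-3β,15-dihydroxy-17-norlabdan-8-one
Product: 21 (13S)-labd-8(17)-ene-3β,15-diol
Conditions: Ph3PCH3Br, KOt-Bu (5 equiv), PhMe, 90 °C
Reagents that add atoms: methyltriphenylphosphonium bromide, C[P+](c1ccccc1)(c1ccccc1)c1ccccc1.[Br-]
Why: Wittig methylenation of the hindered C8 ketone under forcing conditions adds C17, and any base-induced epimerisation at C9 before olefination leads back to the same equatorial side chain.

Step 18
Reactants: 21 (13S)-labd-8(17)-ene-3β,15-diol
Product: 22 (13S)-3β-hydroxylabd-8(17)-en-15-oic acid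
Conditions: TEMPO (cat.), PhI(OAc)2, MeCN–H2O, rt
Reagents that add atoms: water, O
Why: The oxoammonium (TEMPO) oxidation is selective for the primary alcohol and carries it through the aldehyde hydrate to the acid, leaving the hindered secondary 3β-hydroxyl and the alkene alone.

Step 19
Reactants: 22 (13S)-3β-hydroxylabd-8(17)-en-15-oic acid
Product: 23 (13S)-3β,7α-dihydroxylabd-8(17)-en-15-oic acid
Conditions: SeO2 (0.5 equiv), t-BuOOH, CH2Cl2, 0 °C to rt
Reagents that add atoms: selenium dioxide, O=[Se]=O; tert-butyl hydroperoxide, CC(C)(C)OO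
Why: In the Riley allylic oxidation the ene reaction at C17 should remove the axial 7α hydrogen in preference to the hindered C9 methine, and the [2,3]-sigmatropic shift then restores the exocyclic alkene and delivers oxygen to the axial α face of C7.

Step 20
Reactants: 23 (13S)-3β,7α-dihydroxylabd-8(17)-en-15-oic acid
Product: 25 (13S)-3β,7α-diacetoxylabd-8(17)-en-15-oic acid, via mixed acetic anhydride 24 (not isolated)
Conditions: Ac2O, pyridine, DMAP (cat.), rt; then THF–aq. NaHCO3; acidify to pH 3
Reagents that add atoms: acetic anhydride, CC(=O)OC(C)=O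
Why: DMAP-catalysed acylation esterifies both secondary hydroxyls with retention, and the mixed anhydride formed at the carboxyl group is hydrolysed back to the acid in the aqueous work-up.

**Compound list**
1 | (R)-pantolactone | CC1(C)COC(=O)[C@@H]1O | starting material
2 | (3R)-3-(methoxymethoxy)-4,4-dimethyloxolan-2-one | CC1(C)COC(=O)[C@@H]1OCOC | intermediate
3 | (3R)-3-(methoxymethoxy)-4,4-dimethyloxolan-2-ol (anomer mixture) | CC1(C)COC(O)[C@@H]1OCOC | intermediate
4 | (3S)-3-(methoxymethoxy)-2,2-dimethylpent-4-en-1-ol | C=C[C@H](OCOC)C(C)(C)CO | intermediate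
5 | monomethyl (R)-3-methylglutarate [(3R)-5-methoxy-3-methyl-5-oxopentanoic acid] | COC(=O)C[C@H](C)CC(=O)O | starting material
6 | methyl (3R)-5-hydroxy-3-methylpentanoate | COC(=O)C[C@H](C)CCO | intermediate
7 | methyl (3R)-5-[(tert-butyldimethylsilyl)oxy]-3-methylpentanoate | COC(=O)C[C@H](C)CCO[Si](C)(C)C(C)(C)C | intermediate
8 | (3S)-5-[(tert-butyldimethylsilyl)oxy]-3-methylpentan-1-ol | OCC[C@H](C)CCO[Si](C)(C)C(C)(C)C | intermediate
9 | tert-butyl{[(3R)-5-iodo-3-methylpentyl]oxy}dimethylsilane | ICC[C@H](C)CCO[Si](C)(C)C(C)(C)C | intermediate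
10 | methyl acetoacetate | CC(=O)CC(=O)OC | starting material
11 | methyl (5S)-2-acetyl-7-[(tert-butyldimethylsilyl)oxy]-5-methylheptanoate (C2 epimers) | CC(=O)C(CC[C@H](C)CCO[Si](C)(C)C(C)(C)C)C(=O)OC | intermediate
12 | methyl (2E)-2-{(3S)-5-[(tert-butyldimethylsilyl)oxy]-3-methylpentyl}-3-[(4-methylbenzenesulfonyl)oxy]but-2-enoate | C/C(OS(=O)(=O)c1ccc(C)cc1)=C(/CC[C@H](C)CCO[Si](C)(C)C(C)(C)C)C(=O)OC | intermediate
13 | 9-[(3S)-5-(9-borabicyclo[3.3.1]nonan-9-yloxy)-3-(methoxymethoxy)-4,4-dimethylpentyl]-9-borabicyclo[3.3.1]nonane (bis-borane adduct) | C1CCC2CCCC1B2CC[C@H](OCOC)C(C)(C)COB1C2CCCC1CCC2 | intermediate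
14 | methyl (2E,6S)-2-{(3S)-5-[(tert-butyldimethylsilyl)oxy]-3-methylpentyl}-8-hydroxy-6-(methoxymethoxy)-3,7,7-trimethyloct-2-enoate | COC(=O)/C(CC[C@H](C)CCO[Si](C)(C)C(C)(C)C)=C(\C)CC[C@H](OCOC)C(C)(C)CO | intermediate
15 | (3S,6E)-7-{(3S)-5-[(tert-butyldimethylsilyl)oxy]-3-methylpentyl}-8-methoxy-3-(methoxymethoxy)-2,2,6-trimethylnona-6,8-dien-1-ol | C=C(OC)/C(CC[C@H](C)CCO[Si](C)(C)C(C)(C)C)=C(\C)CC[C@H](OCOC)C(C)(C)CO | intermediate
16 | (3S,6E)-7-{(3S)-5-[(tert-butyldimethylsilyl)oxy]-3-methylpentyl}-8-methoxy-3-(methoxymethoxy)-2,2,6-trimethylnona-6,8-dienal | C=C(OC)/C(CC[C@H](C)CCO[Si](C)(C)C(C)(C)C)=C(\C)CC[C@H](OCOC)C(C)(C)C=O | intermediate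
17 | {[(1E,4S,7E)-8-{(3S)-5-[(tert-butyldimethylsilyl)oxy]-3-methylpentyl}-9-methoxy-4-(methoxymethoxy)-3,3,7-trimethyldeca-1,7,9-trien-1-yl]sulfonyl}benzene | C=C(OC)/C(CC[C@H](C)CCO[Si](C)(C)C(C)(C)C)=C(\C)CC[C@H](OCOC)C(C)(C)/C=C/S(=O)(=O)c1ccccc1 | intermediate
18 | (13S)-15-[(tert-butyldimethylsilyl)oxy]-8-methoxy-3β-(methoxymethoxy)-6α-(phenylsulfonyl)-17-norlabd-8-ene (5α-H; 10β-methyl) | COC=1C[C@H](S(=O)(=O)c2ccccc2)[C@H]3C(C)(C)[C@@H](OCOC)CC[C@]3(C)C=1CC[C@H](C)CCO[Si](C)(C)C(C)(C)C | intermediate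
19 | (13S)-15-[(tert-butyldimethylsilyl)oxy]-8-methoxy-3β-(methoxymethoxy)-17-norlabd-8-ene | COC=1CC[C@H]2C(C)(C)[C@@H](OCOC)CC[C@]2(C)C=1CC[C@H](C)CCO[Si](C)(C)C(C)(C)C | intermediate
20 | (13S)-3β,15-dihydroxy-17-norlabdan-8-one (9α-H) | O=C1CC[C@H]2C(C)(C)[C@@H](O)CC[C@]2(C)[C@H]1CC[C@H](C)CCO | intermediate
21 | (13S)-labd-8(17)-ene-3β,15-diol | C=C1CC[C@H]2C(C)(C)[C@@H](O)CC[C@]2(C)[C@H]1CC[C@H](C)CCO | intermediate
22 | (13S)-3β-hydroxylabd-8(17)-en-15-oic acid | C=C1CC[C@H]2C(C)(C)[C@@H](O)CC[C@]2(C)[C@H]1CC[C@H](C)CC(=O)O | intermediate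
23 | (13S)-3β,7α-dihydroxylabd-8(17)-en-15-oic acid | C=C1[C@H](O)C[C@H]2C(C)(C)[C@@H](O)CC[C@]2(C)[C@H]1CC[C@H](C)CC(=O)O | intermediate
24 | mixed acetic anhydride of (13S)-3β,7α-diacetoxylabd-8(17)-en-15-oic acid | C=C1[C@H](OC(C)=O)C[C@H]2C(C)(C)[C@@H](OC(C)=O)CC[C@]2(C)[C@H]1CC[C@H](C)CC(=O)OC(C)=O | intermediate
25 | (13S)-3β,7α-diacetoxylabd-8(17)-en-15-oic acid (CNP0169875.1) | C=C1[C@H](OC(C)=O)C[C@H]2C(C)(C)[C@@H](OC(C)=O)CC[C@]2(C)[C@H]1CC[C@H](C)CC(=O)O | target

**Count and risks**

Total steps: 20. Longest linear sequence: 17 steps (steps 4–20, from compound 5). The branch from compound 1 is 14 steps (steps 1–3 and 10–20).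

Steps most likely to fail:

1. Step 14. The cycloaddition may be too slow, because a quaternary center is formed next to the gem-dimethyl carbon and the tether forces the dienophile onto the less nucleophilic diene terminus. Thermal decay of the enol ether, or loss of trans and facial selectivity, could then compete. The fallback sets out from aldehyde 16 and returns at 19, and uses a nitroalkene as a more reactive and more strongly endo-directing dienophile. Henry addition of nitromethane to 16 (MeNO2, KOt-Bu cat., THF–t-BuOH, 0 °C) should give the nitro aldol F1. Dehydration (MsCl, Et3N, CH2Cl2, −20 °C) should give the (E)-nitro triene F2. Warming in PhMe at 60–80 °C should give the 6α-nitro cycloadduct F3. Radical denitration (Bu3SnH, AIBN, PhMe, 110 °C) then gives 19.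

2. Step 12. The oxidation of the neopentyl alcohol may also oxidise or hydrolyse the sensitive 2-methoxydiene, and one step earlier the free hydroxyl consumes titanium reagent. The fallback sets out from 4 and returns at 17, and builds the dienophile before the diene exists. Oxidation of 4 (TEMPO, PhI(OAc)2, CH2Cl2) gives the aldehyde F4. The Horner–Wadsworth–Emmons reaction with (EtO)2P(O)CH2SO2Ph and NaH gives the vinyl sulfone F5. Hydroboration with 9-BBN-H (1.1 equiv) gives the alkylborane F6. Suzuki–Miyaura coupling with 12 (Pd(OAc)2, SPhos, aq. K3PO4) gives the sulfonyl enoate F7. Methylenation of F7 with Cp2Ti(μ-CH2)(μ-Cl)AlMe2 then gives 17 directly, with no free hydroxyl present.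

3. Step 19. The allylic oxidation may attack C9 instead of C7, run on to the 7-ketone, or give part of the equatorial 7β-alcohol. The fallback sets out from 20 and returns at 23, and puts the oxygen on C7 by enolate chemistry before C17 is added. Kinetic deprotonation of 20 at the less hindered C7 with LiN(i-Pr)2 (3.5 equiv, THF, −78 °C) and trapping with Me3SiCl gives the tris(trimethylsilyl) Δ7-enol ether F8, which is not isolated. Rubottom oxidation (m-CPBA, NaHCO3, CH2Cl2, −20 °C, then citric acid in MeOH) from the α face opposite the C10 methyl should give the 7α-hydroxy ketone F9. Non-basic methylenation (Zn, CH2Br2, TiCl4, THF) gives the triol F10. Primary-selective oxidation (TEMPO, PhI(OAc)2, MeCN–H2O) returns to 23.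

**Further compounds**
F1 | step 14 | (2RS,4S,7E)-8-{(3S)-5-[(tert-butyldimethylsilyl)oxy]-3-methylpentyl}-9-methoxy-4-(methoxymethoxy)-3,3,7-trimethyl-1-nitrodeca-7,9-dien-2-ol | C=C(OC)/C(CC[C@H](C)CCO[Si](C)(C)C(C)(C)C)=C(\C)CC[C@H](OCOC)C(C)(C)C(O)C[N+](=O)[O-]
F2 | step 14 | tert-butyl{[(3S)-5-[(3E,7S,9E)-2-methoxy-7-(methoxymethoxy)-4,8,8-trimethyl-10-nitrodeca-1,3,9-trien-3-yl]-3-methylpentyl]oxy}dimethylsilane | C=C(OC)/C(CC[C@H](C)CCO[Si](C)(C)C(C)(C)C)=C(\C)CC[C@H](OCOC)C(C)(C)/C=C/[N+](=O)[O-]
F3 | step 14 | (13S)-15-[(tert-butyldimethylsilyl)oxy]-8-methoxy-3β-(methoxymethoxy)-6α-nitro-17-norlabd-8-ene | COC=1C[C@H]([N+](=O)[O-])[C@H]3C(C)(C)[C@@H](OCOC)CC[C@]3(C)C=1CC[C@H](C)CCO[Si](C)(C)C(C)(C)C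
F4 | step 12 | (3S)-3-(methoxymethoxy)-2,2-dimethylpent-4-enal | C=C[C@H](OCOC)C(C)(C)C=O
F5 | step 12 | {[(1E,4S)-4-(methoxymethoxy)-3,3-dimethylhexa-1,5-dien-1-yl]sulfonyl}benzene | C=C[C@H](OCOC)C(C)(C)/C=C/S(=O)(=O)c1ccccc1
F6 | step 12 | 9-[(3S,5E)-3-(methoxymethoxy)-4,4-dimethyl-6-(phenylsulfonyl)hex-5-en-1-yl]-9-borabicyclo[3.3.1]nonane | C1CCC2CCCC1B2CC[C@H](OCOC)C(C)(C)/C=C/S(=O)(=O)c1ccccc1
F7 | step 12 | methyl (2E,6S,8E)-2-{(3S)-5-[(tert-butyldimethylsilyl)oxy]-3-methylpentyl}-6-(methoxymethoxy)-3,7,7-trimethyl-9-(phenylsulfonyl)nona-2,8-dienoate | COC(=O)/C(CC[C@H](C)CCO[Si](C)(C)C(C)(C)C)=C(\C)CC[C@H](OCOC)C(C)(C)/C=C/S(=O)(=O)c1ccccc1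
F8 | step 19 | (13S)-3β,8,15-tris(trimethylsilyloxy)-17-norlabd-7-ene | C[Si](C)(C)OC1=CC[C@H]2C(C)(C)[C@@H](O[Si](C)(C)C)CC[C@]2(C)[C@H]1CC[C@H](C)CCO[Si](C)(C)C
F9 | step 19 | (13S)-3β,7α,15-trihydroxy-17-norlabdan-8-one | O=C1[C@H](O)C[C@H]2C(C)(C)[C@@H](O)CC[C@]2(C)[C@H]1CC[C@H](C)CCO
F10 | step 19 | (13S)-labd-8(17)-ene-3β,7α,15-triol | C=C1[C@H](O)C[C@H]2C(C)(C)[C@@H](O)CC[C@]2(C)[C@H]1CC[C@H](C)CCO
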